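| flask | substrate | partner A | partner B | remark | time |
|---|---|---|---|---|---|
| dawn | 0.50 M | 1.2 equiv | 1.4 equiv | run made earlier |  |
| midnight | 0.50 M | 1.2 equiv | 2.2 equiv | run made earlier |  |
| spring | 0.50 M | 0.60 equiv | 1 equiv | run made earlier |  |
| flask | 0.50 M | 1.20 equiv | 1.00 equiv |  | 25 min |

- dawn (time / min: open intermediate / %, target / %): 0.250: 38.1, 3.5; 0.500: 44.4, 10.9; 1.33: 43.4, 27.4; 2.50: 39.8, 32.5; 5.00: 37.1, 36.5; 12.0: 36.6, 37.2; 25.0: 38.6, 38.6
- midnight (time / min: open intermediate / %, target / %): 0.250: 52.3, 8.7; 0.500: 56.0, 19.4; 1.33: 50.7, 40.4; 2.50: 43.0, 52.7; 5.00: 36.8, 61.6; 12.0: 32.7, 67.9; 25.0: 29.6, 70.4
- spring (time / min: open intermediate / %, target / %): 0.250: 33.5, 0.2; 0.833: 48.1, 8.3; 2.50: 47.6, 19.6; 8.00: 48.5, 22.1; 25.0: 47.4, 21.5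

(readings scatter by 1 percentage point)

1. time up to 25 min at which open intermediate stands highest
2. the amount of open intermediate, in percent of the substrate charged, at that time

- the earlier runs were read with a standard deviation of 1 percentage point
- steps thought possible: substrate + partner B -> open intermediate; partner B + partner A -> second intermediate; open intermediate + second intermediate -> target; 2 second intermediate -> homo product

The easy step is to keep books on partner B, the limiting reagent of the flask, where 1.00 equiv must serve substrate and partner A together. Each mole goes one of two ways: onto substrate, giving open intermediate, or onto partner A, giving second intermediate. The spring run supplies the entries. Its readings stand still, within their scatter, from 8.00 min, so we book its whole 1 equiv as consumed. Open intermediate and target together hold 68.9% of the substrate, and that is the first entry. The other 0.311 equiv went to partner A, leaving 0.289 equiv. Of that second entry, 69.1% reached target, and we book the rest as homo product.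

Both ways are taken as first order in partner B, so the remainders are tied together. The spring run gives 1.60 for the selectivity factor, the logarithm of the fraction of substrate left over that of the fraction of partner A left. At equal concentrations, substrate takes partner B faster than partner A does. The last dawn readings give 2.00, which shows the spread of such a reading.

In the flask, the start ratio of the two uses is 1.33, so substrate first takes 57.1% of partner B. Booked at that start share, which is rough for a whole run, our books close near 29.6% target and 27.5% open intermediate. We read that last entry as a floor for the peak. The forecast gives 37.5% at 0.7 min, holding that “open intermediate must peak early, then decline”.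

The flask gives 37.5% at 0.731 min.

    substrate + partner B → open intermediate (k = 0.0770 /M/s)
    partner B + partner A → second intermediate (k = 0.0450 /M/s)
    open intermediate + second intermediate → target (k = 0.100 /M/s)
    2 second intermediate → homo product (k = 0.120 /M/s)

The leftovers of the flask at 25.0 min, 45% of substrate and 63% of partner A, return a selectivity factor of 1.71, and the start ratio stands at 1.4 against our 1.33. The largest single effect on the time of the peak in the flask, though not the main reason for it, is the loss of second intermediate to homo product: without that loss, the peak comes at 0.534 min instead of 0.731 min. Part of the height of the peak comes from the using up of partner B: without it, the flask climbs to 58.3% instead of 37.5%. With 3.00 equiv of partner A, the leftovers 66% and 78% give a factor of 1.71, and open intermediate peaks at 24.0%.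

The numbers in the tables were computed on assumed constants.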